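Ring numbering: C1 = CH bearing C7H2–OAr, C2 = C(CH3)=, C3 = =CH, C4 = CH2, C5 = CH–O-acyl, C6 = C(CH3)2. The SMILES descriptors correspond to 1S,5R.
Enabling feature: C7 on C1 and the oxygen on C5 lie on the same face of the cyclohexene, 1,3 to each other across C6. Both therefore fit into one tetrahydrofuran ring O5–C7–C1–C6–C5, a 6-oxabicyclo[3.2.1]oct-2-ene that the target itself does not contain.
Cuts, in order: C7–OAr (umbelliferone off); acyl–O5, with O5 reconnected to C7 (isovaleryl unit off); C1–C7 (C7 becomes the acetal carbon of a MOM ether on O5); O5–C7; then both C6–CH3 bonds, back to 4-methylanisole.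
Forward: the carbocycle is the reduced arene, C6 is dimethylated and the ketone is reduced. The ether ring closes in the Prins step and is reopened by an acyl iodide, and the coumarin is attached last.
Stereochemistry: C5 comes from a catalytic enantioselective ketone reduction. C1 is relayed from C5, because the short O–CH2 link reaches only one face of C1=C2.

Key step: step 6

Step 1
Reactants: 1 4-methylanisole
Product: 2 1-methoxy-4-methylcyclohexa-1,4-diene
Conditions: Li, NH3(l), EtOH, THF, −78 → −33 °C
Reagents that add atoms: none
Why: Birch reduction of an arene with two donor substituents puts the new hydrogens on unsubstituted carbons, so OMe and CH3 both end up on sp2 carbons of the unconjugated 1,4-diene.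

Step 2
Reactants: 2 1-methoxy-4-methylcyclohexa-1,4-diene
Product: 3 4-methylcyclohex-3-en-1-one
Conditions: oxalic acid (cat.), acetone–H2O, rt
Reagents that add atoms: water, O
Why: Enol ether hydrolysis under weak-acid catalysis is much faster than migration of the remaining double bond, so the β,γ-unsaturated ketone should result, and any conjugated isomer would feed the same dienolate in step 3.

Step 3
Reactants: 3 4-methylcyclohex-3-en-1-one
Product: 5 2,2,4-trimethylcyclohex-3-en-1-one, via monomethyl ketone 4 (not isolated)
Conditions: KOt-Bu (2.3 equiv), THF, 0 °C; MeI (2.6 equiv), 0 °C → rt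
Reagents that add atoms: iodomethane, CI
Why: In this deconjugative α,α-dialkylation the doubly activated C–H between carbonyl and alkene is removed first and the extended dienolate is methylated at its α-carbon; 4 then repeats the sequence, which builds quaternary C6 and keeps the alkene at C1=C2, while limited base and MeI restrain methylation at the other α-carbon.

Step 4
Reactants: 5 2,2,4-trimethylcyclohex-3-en-1-one
Product: 6 (R)-2,2,4-trimethylcyclohex-3-en-1-ol
Conditions: (S)-Me-CBS (10 mol %), BH3·SMe2 (0.7 equiv), THF, −20 °C; MeOH quench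
Reagents that add atoms: none
Why: In this Corey–Bakshi–Shibata reduction quaternary C6 is the large and C4H2 the small ketone substituent (as in tert-alkyl methyl ketones), so the (S)-catalyst should deliver hydride to the face that gives the R carbinol at C5, and the catalysed carbonyl reduction outruns hydroboration of the hindered trisubstituted alkene.

Step 5
Reactants: 6 (R)-2,2,4-trimethylcyclohex-3-en-1-ol; 7 chloromethyl methyl ether
Product: 8 (R)-4-(methoxymethoxy)-1,3,3-trimethylcyclohex-1-ene (MOM ether of 6)
Conditions: MOMCl, i-Pr2NEt, Bu4NI (cat.), CH2Cl2, 0 °C → reflux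
Reagents that add atoms: chloromethyl methyl ether (7), COCCl
Why: This is ordinary O-alkylation with an α-chloro ether (MOM protection), helped by iodide catalysis because the carbinol is neopentyl-like; C5 is untouched and the acetal carbon installed here is the future C7.

Step 6
Reactants: 8 (R)-4-(methoxymethoxy)-1,3,3-trimethylcyclohex-1-ene
Product: 11 (1S,5R)-2,8,8-trimethyl-6-oxabicyclo[3.2.1]oct-2-ene, via oxocarbenium ion 9 (not isolated), via tertiary cation 10 (not isolated)
Conditions: TMSOTf (1.2 equiv), 2,6-di-tert-butyl-4-methylpyridine (1.5 equiv), CH2Cl2 (0.01 M), −78 → −20 °C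
Reagents that add atoms: none
Why: TMSOTf silylates the less hindered methoxy oxygen of 8 and expels MeOSiMe3 to leave oxocarbenium ion 9; with the C5–O bond axial, C1 of the C1=C2 bond attacks its CH2 carbon (the future C7) to give tertiary cation 10, from which the hindered pyridine removes a C3 proton to leave the C2=C3 bond of 11. The closest known reaction type is the Lewis-acid Prins (oxonium-ene) cyclisation of alkoxymethyl ethers of homoallylic alcohols, which turns from pyran to tetrahydrofuran formation when the remote alkene carbon is the more substituted one. The single ring closed, the tetrahydrofuran O5–C7–C1–C6–C5, forms 5-exo with respect to the alkene and endo with respect to the C=O+ bond. The only new stereocentre, C1, is fixed as S by C5, because a two-atom O–CH2 link anchored on the axial C5 oxygen can reach only the ring face that carries this oxygen. The step needs attack at C1 rather than C2, secured by the tertiary C2 cation versus a secondary C1 cation, and proton loss from C3 rather than from CH3 or C1, secured by the Zaitsev preference for the ring alkene and by Bredt strain in a bridgehead C1=C2 alkene. The base keeps the medium free of triflic acid so that the double bond of 8 does not migrate before closure, and a 2-oxonia-Cope escape is unlikely because the C5–C6 bond lies close to the nodal plane of the alkene.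

Step 7
Reactants: 11 (1S,5R)-2,8,8-trimethyl-6-oxabicyclo[3.2.1]oct-2-ene; 12 isovaleryl chloride
Product: 14 (1R,5S)-5-(iodomethyl)-4,6,6-trimethylcyclohex-3-en-1-yl 3-methylbutanoate, via acyloxonium ion 13 (not isolated)
Conditions: i-BuCOCl (1.5 equiv), NaI (2 equiv), MeCN, 0 °C → rt, dark
Reagents that add atoms: isovaleryl chloride (12), CC(C)CC(=O)Cl; sodium iodide, [Na+].[I-]
Why: In this acylative ether cleavage by an acyl iodide made in situ, the tied-back bridging oxygen is acylated to 13 and iodide opens it by SN2 at primary C7 rather than at the secondary, neopentyl-type C5, so the C5–O bond keeps its configuration and the ester and the leaving group arise in one operation.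

Step 8
Reactants: 14 (1R,5S)-5-(iodomethyl)-4,6,6-trimethylcyclohex-3-en-1-yl 3-methylbutanoate; 15 umbelliferone
Product: 16 (1R,5S)-4,6,6-trimethyl-5-{[(2-oxo-2H-chromen-7-yl)oxy]methyl}cyclohex-3-en-1-yl 3-methylbutanoate
Conditions: Cs2CO3 (1.5 equiv), DMF, 50 °C
Reagents that add atoms: umbelliferone (15), O=c1ccc2ccc(O)cc2o1
Why: In this Williamson ether synthesis the weakly basic caesium phenoxide of the acidic phenol 15 displaces the primary iodide by SN2 in a dipolar aprotic solvent, no stereocentre takes part, and the ester and lactone tolerate anhydrous carbonate.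

Compound list
1 | 4-methylanisole | COc1ccc(C)cc1 | starting material
2 | 1-methoxy-4-methylcyclohexa-1,4-diene | COC1=CCC(C)=CC1 | intermediate
3 | 4-methylcyclohex-3-en-1-one | CC1=CCC(=O)CC1 | intermediate
4 | 2,4-dimethylcyclohex-3-en-1-one (racemic, not isolated) | CC1=CC(C)C(=O)CC1 | intermediate
5 | 2,2,4-trimethylcyclohex-3-en-1-one | CC1=CC(C)(C)C(=O)CC1 | intermediate
6 | (R)-2,2,4-trimethylcyclohex-3-en-1-ol | O[C@@H]1CCC(C)=CC1(C)C | intermediate
7 | chloromethyl methyl ether | COCCl | starting material
8 | (R)-4-(methoxymethoxy)-1,3,3-trimethylcyclohex-1-ene | COCO[C@@H]1CCC(C)=CC1(C)C | intermediate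
9 | {[(1R)-2,2,4-trimethylcyclohex-3-en-1-yl]oxy}methylium, the O5=CH2 oxocarbenium ion (not isolated) | C=[O+][C@@H]1CCC(C)=CC1(C)C | intermediate
10 | (1S,5R)-2,8,8-trimethyl-6-oxabicyclo[3.2.1]octan-2-ylium, the tertiary C2 cation (not isolated) | C[C+]1CC[C@H]2OC[C@@H]1C2(C)C | intermediate
11 | (1S,5R)-2,8,8-trimethyl-6-oxabicyclo[3.2.1]oct-2-ene | CC1=CC[C@H]2OC[C@@H]1C2(C)C | intermediate
12 | isovaleryl chloride (3-methylbutanoyl chloride) | CC(C)CC(=O)Cl | starting material
13 | (1S,5R)-2,8,8-trimethyl-6-(3-methylbutanoyl)-6-oxoniabicyclo[3.2.1]oct-2-ene (not isolated) | CC1=CC[C@H]2[O+](C(=O)CC(C)C)C[C@@H]1C2(C)C | intermediate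
14 | (1R,5S)-5-(iodomethyl)-4,6,6-trimethylcyclohex-3-en-1-yl 3-methylbutanoate | CC1=CC[C@@H](OC(=O)CC(C)C)C(C)(C)[C@H]1CI | intermediate
15 | umbelliferone (7-hydroxy-2H-chromen-2-one) | O=c1ccc2ccc(O)cc2o1 | starting material
16 | (1R,5S)-4,6,6-trimethyl-5-{[(2-oxo-2H-chromen-7-yl)oxy]methyl}cyclohex-3-en-1-yl 3-methylbutanoate | CC1=CC[C@@H](OC(=O)CC(C)C)C(C)(C)[C@H]1COc1ccc2ccc(=O)oc2c1 | target

Total step count: 8. Longest linear sequence: 8 (steps 1–8 from 4-methylanisole).

Steps most likely to fail

**Step 6.**
- Risk: both atoms of the O=CH2+ unit end up inside the new five-membered ring, so its overlap with C1 is poor.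
- Closure may then lose out to simple loss of the acetal carbon, to intermolecular attack, or to migration of the ring double bond before the C–C bond forms.
- Proton loss toward the methyl group is a lesser concern.
- Fallback: C7 is delivered to C1 by a Still–Wittig [2,3]-sigmatropic shift from an oxygen at C3. It sets out from 8.
- Allylic oxidation of C3H2 (CrO3·3,5-dimethylpyrazole, CH2Cl2, −20 °C) should give (R)-5-(methoxymethoxy)-2,4,4-trimethylcyclohex-2-en-1-one F1.
- Luche reduction with axial hydride delivery should give the cis-1,3 allylic alcohol F2.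
- KH and ICH2SnBu3 in THF should give the stannylmethyl ether F3.
- n-BuLi in THF at −78 °C triggers tin–lithium exchange and the suprafacial shift. This moves the CH2O unit from O3 to C1 on the face shared with O5, sets C2=C3, and gives the homoallylic alcohol F4.
- Mitsunobu coupling with 15 (PPh3, DIAD, toluene) should give the aryl ether F5.
- HCl in MeOH removes the MOM group to give the alcohol F6.
- Acylation with 12 (pyridine, DMAP) returns to the route at 16. Steps 7 and 8 are bypassed as well.

**Step 7.**
- Risk: O-acylation of the hindered bridging oxygen may be sluggish.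
- Iodide attack or ionisation may occur at the wrong carbon, and adventitious HI may add across the trisubstituted alkene.
- Fallback: cleavage and acylation are separated. It sets out from 11.
- Me2BBr with catalytic Et3N in CH2Cl2 at 0 °C, an SN2-selective boron halide ether cleavage, followed by NaHCO3 work-up should give the bromo alcohol F7.
- Acylation with 12 (pyridine, DMAP, CH2Cl2) should give the bromo ester F8.
- F8 takes the place of 14 under the conditions of step 8, so the route is rejoined at 16.

**Step 8.**
- Risk: substitution at the β-branched C7, next to C1 and quaternary C6, may be slow.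
- E2 loss of the allylic C1–H could then take over.
- Fallback: the carbon–oxygen bond is made from an activated alcohol under neutral conditions instead of from the halide and a phenoxide. It sets out from 14.
- CsOAc in DMF, a much weaker base, should give the primary acetate F9.
- Selective methanolysis of this unhindered acetate (K2CO3, MeOH, 0 °C) should give the hydroxy ester F10, because the neopentyl-type isovalerate reacts far more slowly.
- Mitsunobu coupling with 15 (PPh3, DIAD, toluene) returns to the route at 16.

Further compounds
F1 | step 6 | (R)-5-(methoxymethoxy)-2,4,4-trimethylcyclohex-2-en-1-one | COCO[C@@H]1CC(=O)C(C)=CC1(C)C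
F2 | step 6 | (1S,5R)-5-(methoxymethoxy)-2,4,4-trimethylcyclohex-2-en-1-ol | COCO[C@@H]1C[C@H](O)C(C)=CC1(C)C
F3 | step 6 | tributyl({[(1S,5R)-5-(methoxymethoxy)-2,4,4-trimethylcyclohex-2-en-1-yl]oxy}methyl)stannane | COCO[C@@H]1C[C@H](OC[Sn](CCCC)(CCCC)CCCC)C(C)=CC1(C)C
F4 | step 6 | [(1S,5R)-5-(methoxymethoxy)-2,6,6-trimethylcyclohex-2-en-1-yl]methanol | CC1=CC[C@@H](OCOC)C(C)(C)[C@H]1CO
F5 | step 6 | 7-{[(1S,5R)-5-(methoxymethoxy)-2,6,6-trimethylcyclohex-2-en-1-yl]methoxy}-2H-chromen-2-one | CC1=CC[C@@H](OCOC)C(C)(C)[C@H]1COc1ccc2ccc(=O)oc2c1
F6 | step 6 | 7-{[(1S,5R)-5-hydroxy-2,6,6-trimethylcyclohex-2-en-1-yl]methoxy}-2H-chromen-2-one | CC1=CC[C@@H](O)C(C)(C)[C@H]1COc1ccc2ccc(=O)oc2c1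
F7 | step 7 | (1R,5S)-5-(bromomethyl)-4,6,6-trimethylcyclohex-3-en-1-ol | CC1=CC[C@@H](O)C(C)(C)[C@H]1CBr
F8 | step 7 | (1R,5S)-5-(bromomethyl)-4,6,6-trimethylcyclohex-3-en-1-yl 3-methylbutanoate | CC1=CC[C@@H](OC(=O)CC(C)C)C(C)(C)[C@H]1CBr
F9 | step 8 | (1R,5S)-5-(acetoxymethyl)-4,6,6-trimethylcyclohex-3-en-1-yl 3-methylbutanoate | CC1=CC[C@@H](OC(=O)CC(C)C)C(C)(C)[C@H]1COC(C)=O
F10 | step 8 | (1R,5S)-5-(hydroxymethyl)-4,6,6-trimethylcyclohex-3-en-1-yl 3-methylbutanoate | CC1=CC[C@@H](OC(=O)CC(C)C)C(C)(C)[C@H]1CO
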